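You are given no rate constant for this flask, so build a time constant out of the readings instead.

| flask | X | J | Z | Q | time |
|---|---|---|---|---|---|
| west | 0.120 M | 0.0960 M | 0.00240 M |  |  |
| east | 0.120 M | 0.0960 M | 0.00240 M | 0.0360 M |  |
| south-west | 0.120 M | 0.290 M | 0.00240 M |  |  |
| south | 0.120 M | 0.0960 M | 0.00120 M |  |  |
| south-east | 0.600 M | 0.0960 M | 0.00240 M |  | 40 min |

| run | time / min | [Q] / M |
|---|---|---|
| west run | 1.6 | 0.0016 |
| west run | 2.5 | 0.0026 |
| west run | 4.0 | 0.0063 |
| west run | 6.4 | 0.0109 |
| west run | 10 | 0.0205 |
| west run | 16 | 0.0306 |
| west run | 25 | 0.0483 |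
| west run | 40 | 0.0691 |
| east run | 1.6 | 0.0443 |
| east run | 2.5 | 0.0440 |
| east run | 4.0 | 0.0515 |
| east run | 6.4 | 0.0543 |
| east run | 10 | 0.0646 |
| east run | 16 | 0.0819 |
| east run | 25 | 0.0954 |
| east run | 40 | 0.1153 |
| south-west run | 1.6 | 0.0047 |
| south-west run | 2.5 | 0.0109 |
| south-west run | 4.0 | 0.0143 |
| south-west run | 6.4 | 0.0211 |
| south-west run | 10 | 0.0368 |
| south-west run | 16 | 0.0586 |
| south-west run | 25 | 0.0882 |
| south-west run | 40 | 0.1082 |
| south run | 1.6 | 0.0016 |
| south run | 2.5 | 0.0015 |
| south run | 4.0 | 0.0087 |
| south run | 6.4 | 0.0034 |
| south run | 10 | 0.0124 |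
| south run | 16 | 0.0147 |
| south run | 25 | 0.0344 |
| south run | 40 | 0.0459 |

(standard deviation of a reading: 0.002 M)

- Overall: X + J -> Q, with Z as catalyst.
- Constant volume, constant temperature.
- What is held in complexes is read along with the free species.
- An order is taken over about fifteen percent of the charge, up and down.

1. the exponent of [Z] in the starting rate at the charge of the west run (at the point where two percent of the X have become Q)
2. the exponent of [J] in the starting rate at the charge of the west run (at the point where two percent of the X have become Q)
3. Q in the south-east run at 40 min, as a share of the X charged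

Read across the row at 25 min. The west run stands at 0.0483 M, an average rate of 0.00193 M min⁻¹. The south-west run, with 3.02 times the J, reads only 1.83 times as much, and the south run, with half the Z, reads 0.712 of it. These are readings with their scatter, but in the south-west run the Q made plainly moves less than the J charged.

Now take the south-east flask, where cJ is lower than cX. J is the limiting reagent, so Q made stops at a ceiling of 16.0% of the X charged. Define the clearing time as the charge of J divided by the rate, the time constant of emptying a tank at a steady outflow: 49.7 min at the west rate.

Use two ends of a scale. If the rate ignored cX, the clearing time would stay longer than the 40 min allowed, and Q would reach 12.9% of the X. If the rate followed cX in proportion, it would shrink to 9.94 min, well inside the time. A rise of just 1.24 in rate closes the gap, so my own reckoning commits to the ceiling.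

The forecast says 12.5% (9.5% to 15%), lower than mine, on the ground that “X is nearly saturating”. For the orders it gives 0.7 in Z (0.45 to 1) and 0.7 in J (0.5 to 0.95).

The flask gives 16.0%, which is the ceiling, and orders of 0.94 in Z and 0.51 in J. The forecast's share lies within the tolerance, its Z order is too low, and its J order is too high.

    Z + X ⇌ ZX, settled at all times (1.120 L mol⁻¹)
    ZX + J ⇌ ZXJ, settled at all times (63.90 L mol⁻¹)
    ZXJ → Q + Z (3.870 min⁻¹)
    2 J ⇌ J2, settled at all times (33.60 L mol⁻¹)
    X + J + Q → 2 Q (11.46 L² mol⁻² min⁻¹)

The apparent order in X is 0.75, against 0.57 in the simulated run without the parking of J as J2. Carried up to the south-east charge as a rough estimate, that order gives a clearing time of 14.8 min, and the smaller order gives 19.8 min, so the parking does not set the share. In the south run, the rate where two percent of the X of the west run have turned gives a clearing time of 100 min. Held steady, that rate brings the Q made to half of the X charged in 62.7 min, and the south run takes 50.2 min.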